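- One thing stayed the same through the first 2.00 h of the cedar run: the solid substrate fell by 47 percentage points in the first hour and by 47 points in the second, a ratio of 1.00 as read, so I took its loss over those hours as zero order, with no slowing that these readings show.

- cedar: solid substrate 0.087 M; free catalyst 8.7 mM; the very flask that is asked about, followed so far
- flask: solid substrate 0.087 M; free catalyst 8.7 mM; time 10 h

- cedar (time / h: solid substrate / %, target / %): 1.00: 53, 20; 2.00: 6, 38; 3.00: 1, 36; 4.00: 0, 40

(each reading ± 1.5 percentage points)

- as a solid, counted per litre of solution: solid substrate
- at the start none of the solid substrate is in solution
- what has only dissolved of solid substrate counts as not reacted
- the reaction counts as stopped when no species that holds the solid substrate changes by six tenths of a point or more over the second half of the time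

- at 10 h, what has stopped the reaction, if anything has (for what has run out or reacted, a solid counts together with what of it has only dissolved) (forward and back rates have come level / it is still moving / no working catalyst is left / all of the solid substrate has reacted)
- part of the solid substrate that has turned into other species by 10 h (what has only dissolved does not count)
- the target standing at 10 h, as a percentage of the solid substrate charged

- Over the first 2.00 h the cedar run lost 0.0409 M/h of solid substrate; I named this amount per litre and hour the feed rate.
- Dividing the charge by the feed rate gave a clearing time of 2.13 h, and the flask asked about has the cedar charge and runs for 10 h, which is longer by a factor of 4.69.
- The cedar run lost 5 points in the third hour, but 6% was what stood when that hour began, so I applied no slowing factor and expected the flask to end with its solid gone. That what had dissolved would have reacted as well I took from the cedar target readings, which stayed within 4 points of each other from 2.00 h on.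
- Past the clearing time the cedar run gave target readings of 36% and 40%, with a scatter of 1.5 points, and I committed to their mean, 38.0%.
- The forecast, higher than my mean, said that all of the solid substrate has reacted, with conversion 100% and target 39% (range 34% to 42%), holding that “nothing is left that could hold an equilibrium with the target”.

    starting material + free catalyst ⇌ catalyst intermediate A (K = 22.0 /M, k = 190 /M/min)
    catalyst intermediate A → catalyst intermediate B (k = 0.990 /min)
    catalyst intermediate B → free catalyst + target (k = 1.20 /min)
    solid substrate ⇌ starting material, rate k4*(cs4 - [starting material]) while solid is left; crystals form when [starting material] > cs4 (solubility = 0.0500 M, k = 0.0150 /min)
    target + free catalyst ⇌ isomer of the product + free catalyst, rate k5*[free catalyst]*[target] forward; the back reaction follows from the equilibrium constant (K = 1.70, k = 12.0 /M/min)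

- The flask's answer was that all of the solid substrate has reacted, with conversion 100% and target 37.0%, inside the forecast's range. Nearly all of the flask's conversion stood by 2.13 h, close to the clearing time of 2.13 h, which came from the cedar readings over the first 2.00 h.
- For the neighbour flask with 0.35 M of solid substrate, I took the feed rate as unchanged, which gave a clearing time of 8.56 h, shorter than 10 h. The computed neighbour flask ended with 0% of its solid substrate still there and target at 37.0%.

Readings and results are simulated for an exercise.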